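**Retrosynthetic overview**

1. Licoricidin 20 ⇐ its tris-MOM ether 19 by acetal cleavage (last step).
2. 19 ⇐ ring A benzyl bromide 7 + ring B arylacetyl imide 15. One flask makes C4–C3 (auxiliary-controlled enolate benzylation, then reductive release of the C2–O1 alkoxide) and O1–C8a (alkoxide adds to the C8≡C8a aryne); this closes ring C, the only ring built in the route.
3. Enabling feature: in ring A, C8 is the only unsubstituted carbon and lies between O7 and C8a. A bromine at C8 (already present in starting material 1, where it also blocks that site during prenylation) is a latent aryne that takes O1 at C8a and returns H to C8. C3 is benzylic to ring B and alpha to C2, which stays at the acyl level until the C–C bond exists.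
4. 7 ⇐ 5-bromo-2,4-dihydroxybenzaldehyde 1 (C-prenylation, O4-MOM, O2-methyl, reduction, bromination); 15 ⇐ resorcinol 8 (two directed ortho-metalations: prenyl, then oxirane, which supplies C3, C2 and O1; oxidation; auxiliary).
5. Rings A and B are bought as benzene rings and carry both prenyl groups from the start; C3 (R) comes from (R)-4-benzyloxazolidin-2-one.

Key step: step 11

Remark: atom numbers follow the isoflavan skeleton (O1, C2, C3, C4, C4a, C5–C8, C8a; ring B primed). Step 11 is one flask operation in THF with three successive reagent charges; the species passed on the way are numbered 16–18.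

**Route**

Step 1
Reactants: 1 5-bromo-2,4-dihydroxybenzaldehyde; 2 1-bromo-3-methylbut-2-ene (prenyl bromide)
Product: 3 5-bromo-2,4-dihydroxy-3-(3-methylbut-2-en-1-yl)benzaldehyde
Conditions: KOH (10% aq), 0 °C → rt
Reagents that add atoms: none
Why: Aqueous-base C-alkylation of the resorcinol-type bis-phenoxide (phenoxide C-prenylation) should place the prenyl group on C3, between the two oxygens, because the only other activated ring carbon (C5) is blocked by bromine.

Step 2
Reactants: 3 5-bromo-2,4-dihydroxy-3-(3-methylbut-2-en-1-yl)benzaldehyde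
Product: 4 5-bromo-2-hydroxy-4-(methoxymethoxy)-3-(3-methylbut-2-en-1-yl)benzaldehyde
Conditions: MOMCl, i-Pr2NEt, CH2Cl2, 0 °C
Reagents that add atoms: chloromethyl methyl ether (MOMCl), COCCl
Why: The 2-OH is held in a hydrogen bond to the formyl group, so base-mediated O-alkylation (Williamson-type acetal formation) should take place at the more acidic, free 4-OH.

Step 3
Reactants: 4 5-bromo-2-hydroxy-4-(methoxymethoxy)-3-(3-methylbut-2-en-1-yl)benzaldehyde
Product: 5 5-bromo-2-methoxy-4-(methoxymethoxy)-3-(3-methylbut-2-en-1-yl)benzaldehyde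
Conditions: MeI, K2CO3, DMF, 40 °C
Reagents that add atoms: iodomethane, CI
Why: Williamson O-methylation of the remaining chelated phenol should proceed under slightly forcing conditions and fixes the future C5 methoxy group.

Step 4
Reactants: 5 5-bromo-2-methoxy-4-(methoxymethoxy)-3-(3-methylbut-2-en-1-yl)benzaldehyde
Product: 6 [5-bromo-2-methoxy-4-(methoxymethoxy)-3-(3-methylbut-2-en-1-yl)phenyl]methanol
Conditions: NaBH4, MeOH, 0 °C
Reagents that add atoms: none
Why: Borohydride reduction of the aryl aldehyde should leave the aryl bromide, the acetal and the alkene untouched.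

Step 5
Reactants: 6 [5-bromo-2-methoxy-4-(methoxymethoxy)-3-(3-methylbut-2-en-1-yl)phenyl]methanol
Product: 7 1-bromo-5-(bromomethyl)-4-methoxy-2-(methoxymethoxy)-3-(3-methylbut-2-en-1-yl)benzene
Conditions: CBr4, PPh3, CH2Cl2, 0 °C; used crude
Reagents that add atoms: carbon tetrabromide, BrC(Br)(Br)Br
Why: The Appel reaction should convert the benzylic alcohol into the bromide under neutral conditions that spare the MOM ether and the prenyl group; all ring positions open to self-alkylation are substituted.

Step 6
Reactants: 8 resorcinol (benzene-1,3-diol)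
Product: 9 1,3-bis(methoxymethoxy)benzene
Conditions: NaH, MOMCl, DMF, 0 °C → rt
Reagents that add atoms: chloromethyl methyl ether (MOMCl), COCCl
Why: Double Williamson-type O-alkylation installs two acetal groups that protect the phenols and direct the two metalations that follow.

Step 7
Reactants: 9 1,3-bis(methoxymethoxy)benzene; 2 1-bromo-3-methylbut-2-ene
Product: 10 1,3-bis(methoxymethoxy)-2-(3-methylbut-2-en-1-yl)benzene
Conditions: n-BuLi, THF, 0 °C; then CuI (10 mol %), 2, −78 → 0 °C
Reagents that add atoms: none
Why: Directed ortho-metalation should occur at C2, the carbon flanked by both OMOM groups, and copper-catalyzed allylic substitution should then deliver the linear prenyl group.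

Step 8
Reactants: 10 1,3-bis(methoxymethoxy)-2-(3-methylbut-2-en-1-yl)benzene; 11 oxirane
Product: 12 2-[2,4-bis(methoxymethoxy)-3-(3-methylbut-2-en-1-yl)phenyl]ethan-1-ol
Conditions: n-BuLi, TMEDA, THF, 0 °C; then 11, −78 °C → rt
Reagents that add atoms: none
Why: A second directed ortho-metalation next to an OMOM group (C4 and C6 are equivalent and the only ring positions ortho to a directing group) followed by epoxide opening with the aryllithium should attach the two-carbon chain that becomes C3 and C2.

Step 9
Reactants: 12 2-[2,4-bis(methoxymethoxy)-3-(3-methylbut-2-en-1-yl)phenyl]ethan-1-ol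
Product: 13 2-[2,4-bis(methoxymethoxy)-3-(3-methylbut-2-en-1-yl)phenyl]acetic acid
Conditions: TEMPO (cat.), PhI(OAc)2, MeCN/H2O, rt
Reagents that add atoms: water, O
Why: Oxoammonium-catalyzed oxidation of the primary alcohol through the aldehyde hydrate should give the acid without touching the trisubstituted alkene or the acetals.

Step 10
Reactants: 13 2-[2,4-bis(methoxymethoxy)-3-(3-methylbut-2-en-1-yl)phenyl]acetic acid; 14 (R)-4-benzyloxazolidin-2-one
Product: 15 (R)-4-benzyl-3-{2-[2,4-bis(methoxymethoxy)-3-(3-methylbut-2-en-1-yl)phenyl]acetyl}oxazolidin-2-one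
Conditions: t-BuCOCl, Et3N, THF, −20 °C; then 14, LiCl, rt
Reagents that add atoms: none
Why: N-Acylation of the oxazolidinone through the mixed pivalic anhydride (LiCl/Et3N protocol) should give the imide without enolizing the arylacetyl unit.

Step 11
Reactants: 15 (R)-4-benzyl-3-{2-[2,4-bis(methoxymethoxy)-3-(3-methylbut-2-en-1-yl)phenyl]acetyl}oxazolidin-2-one; 7 1-bromo-5-(bromomethyl)-4-methoxy-2-(methoxymethoxy)-3-(3-methylbut-2-en-1-yl)benzene
Product: 19 (3R)-3-[2,4-bis(methoxymethoxy)-3-(3-methylbut-2-en-1-yl)phenyl]-5-methoxy-7-(methoxymethoxy)-6-(3-methylbut-2-en-1-yl)chromane, via alkylated imide 16 (not isolated), via bromo alcohol 17 (not isolated), via aryne 18 (not isolated)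
Conditions: NaN(SiMe3)2, THF, −78 °C, then 7, −78 → −40 °C; then LiBH4, MeOH, 0 °C; then lithium 2,2,6,6-tetramethylpiperidide (LiTMP, excess), −78 → 0 °C; aq NH4Cl
Reagents that add atoms: none
Why: The sodium Z-enolate of 15, chelated to the oxazolidinone carbonyl, should be benzylated by 7 on the face opposite the auxiliary benzyl group (Evans asymmetric alkylation), which forms C4–C3 and sets C3 as R, and LiBH4 should then cleave the imide reductively so that C2 becomes the CH2–OLi group carrying O1. LiTMP should remove H8a, the only hydrogen ortho to the C8 bromine, LiBr is lost to give the C8≡C8a aryne, and the tethered alkoxide O1 adds to C8a in a 6-exo-dig closure of ring C while the C8 aryllithium, held between O7 and O1, is protonated to restore H8. The closest known reaction types are the Evans benzylation and LiBH4 reduction of arylacetyl oxazolidinones used for isoflavans, and the base-mediated benzyne cyclization of 3-(3-halophenyl)propan-1-ols to chromans. The only new stereocenter, C3, is controlled by the (R)-4-benzyl auxiliary and is no longer acidic after the reduction, so the strongly basic ring closure cannot scramble it. The step needs O1 to end on C8a and not on C8, and three things secure this: the aryne can form only toward C8a because C7 carries OMOM, a 3-alkoxyaryne is attacked meta to the alkoxy group, and attack at C8 would require a meta-bridged seven-membered ring. Competition from the amide base for the aryne is limited by the intramolecular delivery of O1 and the bulk of the tetramethylpiperidide.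

Step 12
Reactants: 19 (3R)-3-[2,4-bis(methoxymethoxy)-3-(3-methylbut-2-en-1-yl)phenyl]-5-methoxy-7-(methoxymethoxy)-6-(3-methylbut-2-en-1-yl)chromane
Product: 20 licoricidin, 4-[(3R)-7-hydroxy-5-methoxy-6-(3-methylbut-2-en-1-yl)chroman-3-yl]-2-(3-methylbut-2-en-1-yl)benzene-1,3-diol
Conditions: HCl (3 M aq), MeOH, 40 °C
Reagents that add atoms: none
Why: Acid-catalyzed acetal exchange of the three aryl MOM ethers with methanol should free the phenols under conditions mild enough to leave the prenyl groups and the non-acidic C3 stereocenter unchanged.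

**Compound list**

1 | 5-bromo-2,4-dihydroxybenzaldehyde | O=Cc1cc(Br)c(O)cc1O | starting material
2 | 1-bromo-3-methylbut-2-ene (prenyl bromide) | CC(C)=CCBr | starting material
3 | 5-bromo-2,4-dihydroxy-3-(3-methylbut-2-en-1-yl)benzaldehyde | O=Cc1cc(Br)c(O)c(CC=C(C)C)c1O | intermediate
4 | 5-bromo-2-hydroxy-4-(methoxymethoxy)-3-(3-methylbut-2-en-1-yl)benzaldehyde | O=Cc1cc(Br)c(OCOC)c(CC=C(C)C)c1O | intermediate
5 | 5-bromo-2-methoxy-4-(methoxymethoxy)-3-(3-methylbut-2-en-1-yl)benzaldehyde | O=Cc1cc(Br)c(OCOC)c(CC=C(C)C)c1OC | intermediate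
6 | [5-bromo-2-methoxy-4-(methoxymethoxy)-3-(3-methylbut-2-en-1-yl)phenyl]methanol | OCc1cc(Br)c(OCOC)c(CC=C(C)C)c1OC | intermediate
7 | 1-bromo-5-(bromomethyl)-4-methoxy-2-(methoxymethoxy)-3-(3-methylbut-2-en-1-yl)benzene | BrCc1cc(Br)c(OCOC)c(CC=C(C)C)c1OC | intermediate
8 | resorcinol (benzene-1,3-diol) | Oc1cccc(O)c1 | starting material
9 | 1,3-bis(methoxymethoxy)benzene | COCOc1cccc(OCOC)c1 | intermediate
10 | 1,3-bis(methoxymethoxy)-2-(3-methylbut-2-en-1-yl)benzene | COCOc1cccc(OCOC)c1CC=C(C)C | intermediate
11 | oxirane | C1CO1 | starting material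
12 | 2-[2,4-bis(methoxymethoxy)-3-(3-methylbut-2-en-1-yl)phenyl]ethan-1-ol | OCCc1ccc(OCOC)c(CC=C(C)C)c1OCOC | intermediate
13 | 2-[2,4-bis(methoxymethoxy)-3-(3-methylbut-2-en-1-yl)phenyl]acetic acid | OC(=O)Cc1ccc(OCOC)c(CC=C(C)C)c1OCOC | intermediate
14 | (R)-4-benzyloxazolidin-2-one | O=C1N[C@H](Cc2ccccc2)CO1 | starting material
15 | (R)-4-benzyl-3-{2-[2,4-bis(methoxymethoxy)-3-(3-methylbut-2-en-1-yl)phenyl]acetyl}oxazolidin-2-one | O=C(Cc1ccc(OCOC)c(CC=C(C)C)c1OCOC)N1[C@H](Cc2ccccc2)COC1=O | intermediate
16 | (R)-4-benzyl-3-{(2R)-2-[2,4-bis(methoxymethoxy)-3-(3-methylbut-2-en-1-yl)phenyl]-3-[5-bromo-2-methoxy-4-(methoxymethoxy)-3-(3-methylbut-2-en-1-yl)phenyl]propanoyl}oxazolidin-2-one | COc1c(CC=C(C)C)c(OCOC)c(Br)cc1C[C@H](c1ccc(OCOC)c(CC=C(C)C)c1OCOC)C(=O)N1[C@H](Cc2ccccc2)COC1=O | intermediate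
17 | (2R)-2-[2,4-bis(methoxymethoxy)-3-(3-methylbut-2-en-1-yl)phenyl]-3-[5-bromo-2-methoxy-4-(methoxymethoxy)-3-(3-methylbut-2-en-1-yl)phenyl]propan-1-ol (present as its lithium alkoxide) | COc1c(CC=C(C)C)c(OCOC)c(Br)cc1C[C@H](c1ccc(OCOC)c(CC=C(C)C)c1OCOC)CO | intermediate
18 | C8≡C8a aryne formed from 17 by loss of HBr, (2R)-2-[2,4-bis(methoxymethoxy)-3-(3-methylbut-2-en-1-yl)phenyl]-3-[5,6-didehydro-2-methoxy-4-(methoxymethoxy)-3-(3-methylbut-2-en-1-yl)phenyl]propan-1-ol (drawn as the alcohol, present as its lithium alkoxide) | COC1=C(C[C@H](c2ccc(OCOC)c(CC=C(C)C)c2OCOC)CO)C#CC(OCOC)=C1CC=C(C)C | intermediate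
19 | (3R)-3-[2,4-bis(methoxymethoxy)-3-(3-methylbut-2-en-1-yl)phenyl]-5-methoxy-7-(methoxymethoxy)-6-(3-methylbut-2-en-1-yl)chromane | COc1c(CC=C(C)C)c(OCOC)cc2c1C[C@H](c1ccc(OCOC)c(CC=C(C)C)c1OCOC)CO2 | intermediate
20 | licoricidin, 4-[(3R)-7-hydroxy-5-methoxy-6-(3-methylbut-2-en-1-yl)chroman-3-yl]-2-(3-methylbut-2-en-1-yl)benzene-1,3-diol | COc1c(CC=C(C)C)c(O)cc2c1C[C@H](c1ccc(O)c(CC=C(C)C)c1O)CO2 | target

**Step count and risks**

Total step count: 12. Longest linear sequence: 7 steps (steps 6–10, 11, 12 from resorcinol; equally steps 1–5, 11, 12 from 1).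

Steps most likely to fail:

1. Step 11. Boron hydride residues may reduce the aryne or hold O1 as a borate so that the closure stalls. The amide base may add to the aryne or move the prenyl double bonds into conjugation, and excess base may epimerize C3 of 16 before the reduction. The fallback gives up the one-flask design and runs three separate, individually known operations with purification. It sets out from 15 and 7: Evans benzylation (NaN(SiMe3)2, THF, −78 °C) with isolation of 16 and removal of any minor diastereomer, then LiBH4 reduction with isolation of 17. Pure 17, free of hydride and of hindered amide, is then closed in a separate flask with the NaNH2/NaOt-Bu complex base in THF (benzyne cyclization). It comes back to the route at 19 (no new compound: F0).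

2. Step 1. O-Alkylation and double alkylation may outrun C-alkylation of the bis-phenoxide. The fallback builds the C-prenyl group by sigmatropic rearrangement and sets out from 1. Copper-catalyzed O-alkylation of the free 4-OH with 3-chloro-3-methylbut-1-yne (DBU, CuCl2 cat., MeCN, 0 °C) should give 5-bromo-2-hydroxy-4-[(2-methylbut-3-yn-2-yl)oxy]benzaldehyde F1. Semihydrogenation (H2, Pd/CaCO3 poisoned with Pb(OAc)2, quinoline, EtOAc) should give 5-bromo-2-hydroxy-4-[(2-methylbut-3-en-2-yl)oxy]benzaldehyde F2. Aromatic Claisen rearrangement (N,N-diethylaniline, 130 °C) can only reach the one free ortho carbon, C3, because the other is brominated. It comes back to the route at 3.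

3. Step 12. Protonation of the prenyl alkenes may lead to ring closure onto the neighbouring free phenols or to hydration while the acetals are being cleaved. The fallback replaces protic solvolysis by an acetal-to-silyl ether exchange and sets out from 19. Trimethylsilyl triflate with 2,2'-bipyridyl (MeCN, 0 °C) should transfer the methoxymethyl groups to the pyridine base and leave the tris(trimethylsilyl) ether of licoricidin, (3R)-3-[2,4-bis(trimethylsilyloxy)-3-(3-methylbut-2-en-1-yl)phenyl]-5-methoxy-6-(3-methylbut-2-en-1-yl)-7-(trimethylsilyloxy)chromane F3. Methanolysis (K2CO3, MeOH, 0 °C) should then release the phenols. It comes back to the route at 20.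

**Further compounds**

F0 | step 11 | none | none
F1 | step 1 | 5-bromo-2-hydroxy-4-[(2-methylbut-3-yn-2-yl)oxy]benzaldehyde | O=Cc1cc(Br)c(OC(C)(C)C#C)cc1O
F2 | step 1 | 5-bromo-2-hydroxy-4-[(2-methylbut-3-en-2-yl)oxy]benzaldehyde | O=Cc1cc(Br)c(OC(C)(C)C=C)cc1O
F3 | step 12 | (3R)-3-[2,4-bis(trimethylsilyloxy)-3-(3-methylbut-2-en-1-yl)phenyl]-5-methoxy-6-(3-methylbut-2-en-1-yl)-7-(trimethylsilyloxy)chromane | COc1c(CC=C(C)C)c(O[Si](C)(C)C)cc2c1C[C@H](c1ccc(O[Si](C)(C)C)c(CC=C(C)C)c1O[Si](C)(C)C)CO2
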